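**Plan**

- Drimane numbering is used: decalin C1–C10, C11 on C9, C12 on C8, two methyls on C4, C15 on C10. The retrosynthesis removes the acetate and the C11–O aryl ether, opens ring A at C3–C4, then cuts ring B at C9–C10 and C5–C6 after adding a temporary O11–C1 ester bond.
- The enabling feature is ring B: C6=C7–C8(CH3)=C9–C11–O is a 3-methylpentadienol, C1–C10(CH3)=C5–C4 is an E-methylbutenedioate, and acylation of O11 by C1 gives the five-membered ring C9–C11–O–C1–C10.
- Forward: the dienyl half-ester is made by Wittig olefination and turned into the imide; one cycloaddition closes ring B and the lactone; C4 becomes an isopropenyl group; the lactone is opened and C1 extended by C2–C3; a radical C3–C4 bond closes ring A; coumarin and acetate go on last.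
- Stereochemistry: C5 (absolute) from the chiral divalent copper catalyst; C10 and C9 relative to C5 from the E dienophile, the E diene and the imide-endo transition state; C3 from a chair radical closure with oxygen equatorial.

Key step: step 6

Assumption: the SMILES is read as the (3R,5S,9R,10R) compound (acetoxy equatorial, cis to the C10 methyl and to C11; H5 trans to the C10 methyl), and the face selection of the copper catalyst is taken from the square-planar chelate model of N-enoyl oxazolidinones, which calls for the (R,R) ligand.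

**Route**

Step 1
Reactants: 1 (2E)-3-methylpent-2-en-4-yn-1-ol
Product: 2 (2E)-3-methylpenta-2,4-dien-1-ol
Conditions: H2 (1 atm), Pd/CaCO3 poisoned with Pb(OAc)2, quinoline, Et2O, 0 °C, stopped at 1 equiv H2
Reagents that add atoms: none
Why: Semihydrogenation of a terminal alkyne over lead-poisoned palladium should stop at the alkene, and the existing E trisubstituted double bond is not touched.

Step 2
Reactants: 2 (2E)-3-methylpenta-2,4-dien-1-ol; 3 2-bromopropanoyl bromide (racemic)
Product: 4 (2E)-3-methylpenta-2,4-dien-1-yl 2-bromopropanoate (racemic)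
Conditions: pyridine, CH2Cl2, −20 to 0 °C
Reagents that add atoms: none
Why: O-Acylation of a primary allylic alcohol by an acyl bromide is much faster than any reaction at the secondary alkyl bromide.

Step 3
Reactants: 4 (2E)-3-methylpenta-2,4-dien-1-yl 2-bromopropanoate
Product: 6 (2E)-3-methylpenta-2,4-dien-1-yl 2-(triphenylphosphoranylidene)propanoate, via phosphonium bromide 5 (not isolated)
Conditions: PPh3, MeCN, 60 °C; then aq NaOH, CH2Cl2, 0 °C
Reagents that add atoms: triphenylphosphine, c1ccc(cc1)P(c1ccccc1)c1ccccc1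
Why: SN2 quaternisation of PPh3 by the α-bromo ester and deprotonation is the standard preparation of a stabilised Wittig ylide, and the racemic centre is erased.

Step 4
Reactants: 6 (2E)-3-methylpenta-2,4-dien-1-yl 2-(triphenylphosphoranylidene)propanoate; 7 glyoxylic acid monohydrate
Product: 8 (2E)-3-methyl-4-{[(2E)-3-methylpenta-2,4-dien-1-yl]oxy}-4-oxobut-2-enoic acid
Conditions: CH2Cl2, 0 °C to rt
Reagents that add atoms: none
Why: Wittig olefination of glyoxylic acid with a stabilised α-methyl ylide should give the E alkene (carboxyl trans to the ester, the mesaconate geometry), and it fixes by construction that the free acid sits on the CH carbon (C4) and the dienyl ester on the methyl-bearing carbon (C1 on C10).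

Step 5
Reactants: 8 (2E)-3-methyl-4-{[(2E)-3-methylpenta-2,4-dien-1-yl]oxy}-4-oxobut-2-enoic acid; 9 oxazolidin-2-one
Product: 11 (2E)-3-methylpenta-2,4-dien-1-yl (2E)-2-methyl-4-oxo-4-(2-oxo-1,3-oxazolidin-3-yl)but-2-enoate, via mixed pivalic anhydride 10 (not isolated)
Conditions: t-BuCOCl, Et3N, THF, −20 °C; then oxazolidin-2-one, LiCl, −20 °C to rt
Reagents that add atoms: pivaloyl chloride, CC(C)(C)C(=O)Cl (its acyl group stays only in intermediate 10)
Why: N-Acylation of an oxazolidinone through a mixed pivalic anhydride with LiCl/Et3N is routine for unsaturated acids, and attack occurs at the unhindered butenoyl carbonyl, not the pivaloyl one.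

Step 6
Reactants: 11 (2E)-3-methylpenta-2,4-dien-1-yl (2E)-2-methyl-4-oxo-4-(2-oxo-1,3-oxazolidin-3-yl)but-2-enoate
Product: 12 (3aR,7S,7aS)-4,7a-dimethyl-7-[(2-oxo-1,3-oxazolidin-3-yl)carbonyl]-3a,6,7,7a-tetrahydro-2-benzofuran-1(3H)-one (trans-fused lactone; C3a = C9, C7 = C5, C7a = C10)
Conditions: [Cu((R,R)-t-Bu-box)](SbF6)2 (10 mol %), CH2Cl2, 25 °C (t-Bu-box = 2,2'-(propane-2,2-diyl)bis[(4R)-4-tert-butyl-4,5-dihydro-1,3-oxazole], C17H30N2O2)
Reagents that add atoms: none
Why: Proposed new method: bidentate chelation of the acyl oxazolidinone to the divalent copper bis(oxazoline) cation lowers the LUMO of the mesaconyl alkene, and the tethered E diene adds in a concerted, asynchronous [4+2] in which the C9–C10 bond (to the imide β-carbon) leads and C5–C6 follows; the closest known reaction types are the copper bis(oxazoline)-catalysed intramolecular Diels–Alder of trienyl imides and the thermal intramolecular Diels–Alder of pentadienyl fumarates and mesaconates, which have not been combined on an ester-tethered substrate. Ring B closes as the six-membered cycloaddition ring and the γ-lactone closes as the five-membered tether ring (C9, C11, O, C1, C10) of a nona-1,3,8-triene-type cyclisation, trans-fused because the tether carbonyl C1 lies exo. C5 is set in the absolute sense by the ligand, whose tert-butyl group covers the Re face of C5 in the square-planar s-cis chelate so that C6 bonds to the Si face; C10 follows from C5 through suprafacial addition to the E alkene (C4 and the C10 methyl cis); C9 follows from the E geometry of C8=C9 together with the imide-endo, tether-exo transition state, which places C11 cis to the C10 methyl. The step needs endo placement of the imide and a single enantioface: the first is favoured because only the imide is activated and because E dienophile esters of this tether length already prefer the trans-fused lactone thermally, the second is imposed by the C2-symmetric ligand on an achiral substrate. Regiochemistry is not at issue, since the three-atom tether allows only the C9–C10/C5–C6 union.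

Step 7
Reactants: 12 (3aR,7S,7aS)-lactone imide
Product: 13 S-ethyl (3aR,7S,7aS)-4,7a-dimethyl-1-oxo-1,3,3a,6,7,7a-hexahydro-2-benzofuran-7-carbothioate
Conditions: EtSH, n-BuLi, THF, 0 °C; aq NH4Cl
Reagents that add atoms: ethanethiol, CCS (used as lithium ethanethiolate, [Li+].CC[S-])
Why: Lithium thiolate transacylation cleaves N-acyl oxazolidinones at the exocyclic carbonyl even when hindered, while the soft thiolate leaves the lactone alone and the equatorial C5 acyl group has no drive to epimerise.

Step 8
Reactants: 13 S-ethyl thioester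
Product: 14 (3aR,7S,7aS)-7-acetyl-4,7a-dimethyl-3a,6,7,7a-tetrahydro-2-benzofuran-1(3H)-one
Conditions: Me2CuLi (from MeLi and CuI), Et2O, −78 to −40 °C; aq NH4Cl
Reagents that add atoms: lithium dimethylcuprate, [Li+].C[Cu-]C
Why: Cuprate acylation of a thioester stops at the methyl ketone because ketones and lactones are inert to the cuprate at low temperature.

Step 9
Reactants: 14 methyl ketone
Product: 15 (3aR,7R,7aR)-4,7a-dimethyl-7-(prop-1-en-2-yl)-3a,6,7,7a-tetrahydro-2-benzofuran-1(3H)-one (same spatial arrangement as 12)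
Conditions: Ph3PCH3Br, KOt-Bu, THF, 0 °C to rt
Reagents that add atoms: methylenetriphenylphosphorane, C=P(c1ccccc1)(c1ccccc1)c1ccccc1 (from methyltriphenylphosphonium bromide)
Why: Wittig methylenation takes the ketone far faster than the hindered lactone on the quaternary carbon, and reversible enolisation cannot harm C5 because its equatorial substituent is the stable arrangement.

Step 10
Reactants: 15 isopropenyl lactone
Product: 16 (3aR,7R,7aR)-4,7a-dimethyl-7-(prop-1-en-2-yl)-1,3,3a,6,7,7a-hexahydro-2-benzofuran-1-ol (lactol, both C1 anomers)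
Conditions: i-Bu2AlH (1.2 equiv), CH2Cl2, −78 °C; aq potassium sodium tartrate
Reagents that add atoms: none
Why: Partial reduction of a lactone with i-Bu2AlH stops at the aluminium hemiacetal at −78 °C, and no other reducible group is present.

Step 11
Reactants: 16 lactol
Product: 17 3-[(1R,2R,6R)-2-(hydroxymethyl)-1,3-dimethyl-6-(prop-1-en-2-yl)cyclohex-3-en-1-yl]prop-2-enenitrile (E/Z mixture; ring C1 = C10, C2 = C9, C6 = C5)
Conditions: Ph3P=CHCN, toluene, 90 °C
Reagents that add atoms: (triphenylphosphoranylidene)acetonitrile, N#CC=P(c1ccccc1)(c1ccccc1)c1ccccc1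
Why: Wittig olefination of the lactol through its open hydroxy aldehyde adds C2 and C3, and the base-free conditions should hold back conjugate re-addition of the C11 hydroxyl, which would have to form a strained trans-fused tetrahydrofuran.

Step 12
Reactants: 17 unsaturated nitrile
Product: 18 3-[(1R,2R,6R)-2-(hydroxymethyl)-1,3-dimethyl-6-(prop-1-en-2-yl)cyclohex-3-en-1-yl]propanenitrile
Conditions: Mg turnings, MeOH, 0 °C to rt
Reagents that add atoms: none
Why: Dissolving-metal conjugate reduction with Mg in MeOH transfers electrons only to the conjugated nitrile, so both alkene isomers converge on the saturated nitrile and the isopropenyl and ring alkenes stay.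

Step 13
Reactants: 18 saturated nitrile
Product: 20 3-[(1R,2R,6R)-2-(hydroxymethyl)-1,3-dimethyl-6-(prop-1-en-2-yl)cyclohex-3-en-1-yl]propanal, via aldimine 19 (not isolated)
Conditions: i-Bu2AlH (2.5 equiv), CH2Cl2, −78 °C; then aq potassium sodium tartrate, wet SiO2
Reagents that add atoms: water, O
Why: After the hydroxyl has consumed one equivalent, i-Bu2AlH adds once to the nitrile and the N-aluminio imine hydrolyses to the aldehyde on mild work-up, so over-reduction is not possible.

Step 14
Reactants: 20 hydroxy aldehyde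
Product: 21 (3R,5S,9R,10R)-drim-7-ene-3,11-diol
Conditions: Fe(acac)3 (0.5 equiv), PhSiH3 (2.5 equiv), EtOH, 60 °C
Reagents that add atoms: none
Why: Iron-hydride hydrogen-atom transfer to the 1,1-disubstituted alkene gives the tertiary C4 radical, which closes ring A by 6-exo addition to the aldehyde carbon (a known radical cyclisation of alkene-tethered carbonyl compounds) through a chair with the oxygen pseudo-equatorial, setting C3 with the hydroxyl equatorial and cis to the C10 methyl.

Step 15
Reactants: 21 (3R,5S,9R,10R)-drim-7-ene-3,11-diol; 22 umbelliferone (7-hydroxy-2H-chromen-2-one)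
Product: 23 7-{[(3R,5S,9R,10R)-3-hydroxydrim-7-en-11-yl]oxy}-2H-chromen-2-one
Conditions: PPh3, DIAD, THF, 0 °C to rt
Reagents that add atoms: none
Why: Mitsunobu etherification activates the primary C11 hydroxyl and not the secondary C3 hydroxyl flanked by the geminal methyls, and the acidic phenol is a good partner; no stereocentre is involved.

Step 16
Reactants: 23 hydroxy ether
Product: 24 (3R,5S,9R,10R)-11-[(2-oxo-2H-chromen-7-yl)oxy]drim-7-en-3-yl acetate (target)
Conditions: Ac2O, pyridine, DMAP (cat.), CH2Cl2, rt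
Reagents that add atoms: acetic anhydride, CC(=O)OC(C)=O
Why: DMAP-catalysed acetylation of the equatorial secondary alcohol proceeds with retention at C3 and leaves the coumarin untouched.

**Compound list**

1 | (2E)-3-methylpent-2-en-4-yn-1-ol | C#C/C(C)=C/CO | starting material
2 | (2E)-3-methylpenta-2,4-dien-1-ol | C=C/C(C)=C/CO | intermediate
3 | 2-bromopropanoyl bromide (racemic) | CC(Br)C(Br)=O | starting material
4 | (2E)-3-methylpenta-2,4-dien-1-yl 2-bromopropanoate (racemic) | C=C/C(C)=C/COC(=O)C(C)Br | intermediate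
5 | (1-{[(2E)-3-methylpenta-2,4-dien-1-yl]oxy}-1-oxopropan-2-yl)triphenylphosphonium bromide | C=C/C(C)=C/COC(=O)C(C)[P+](c1ccccc1)(c1ccccc1)c1ccccc1.[Br-] | intermediate
6 | (2E)-3-methylpenta-2,4-dien-1-yl 2-(triphenylphosphoranylidene)propanoate | C=C/C(C)=C/COC(=O)C(C)=P(c1ccccc1)(c1ccccc1)c1ccccc1 | intermediate
7 | glyoxylic acid monohydrate | OC(O)C(=O)O | starting material
8 | (2E)-3-methyl-4-{[(2E)-3-methylpenta-2,4-dien-1-yl]oxy}-4-oxobut-2-enoic acid | C=C/C(C)=C/COC(=O)/C(C)=C/C(=O)O | intermediate
9 | oxazolidin-2-one | O=C1NCCO1 | starting material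
10 | mixed anhydride of 8 with pivalic acid | C=C/C(C)=C/COC(=O)/C(C)=C/C(=O)OC(=O)C(C)(C)C | intermediate
11 | (2E)-3-methylpenta-2,4-dien-1-yl (2E)-2-methyl-4-oxo-4-(2-oxo-1,3-oxazolidin-3-yl)but-2-enoate | C=C/C(C)=C/COC(=O)/C(C)=C/C(=O)N1CCOC1=O | intermediate
12 | (3aR,7S,7aS)-4,7a-dimethyl-7-[(2-oxo-1,3-oxazolidin-3-yl)carbonyl]-3a,6,7,7a-tetrahydro-2-benzofuran-1(3H)-one | O=C1OC[C@@H]2C(C)=CC[C@H](C(=O)N3CCOC3=O)[C@@]12C | intermediate
13 | S-ethyl (3aR,7S,7aS)-4,7a-dimethyl-1-oxo-1,3,3a,6,7,7a-hexahydro-2-benzofuran-7-carbothioate | O=C1OC[C@@H]2C(C)=CC[C@H](C(=O)SCC)[C@@]12C | intermediate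
14 | (3aR,7S,7aS)-7-acetyl-4,7a-dimethyl-3a,6,7,7a-tetrahydro-2-benzofuran-1(3H)-one | O=C1OC[C@@H]2C(C)=CC[C@H](C(C)=O)[C@@]12C | intermediate
15 | (3aR,7R,7aR)-4,7a-dimethyl-7-(prop-1-en-2-yl)-3a,6,7,7a-tetrahydro-2-benzofuran-1(3H)-one | O=C1OC[C@@H]2C(C)=CC[C@H](C(C)=C)[C@@]12C | intermediate
16 | (3aR,7R,7aR)-4,7a-dimethyl-7-(prop-1-en-2-yl)-1,3,3a,6,7,7a-hexahydro-2-benzofuran-1-ol (anomer mixture) | OC1OC[C@@H]2C(C)=CC[C@H](C(C)=C)[C@@]12C | intermediate
17 | 3-[(1R,2R,6R)-2-(hydroxymethyl)-1,3-dimethyl-6-(prop-1-en-2-yl)cyclohex-3-en-1-yl]prop-2-enenitrile (E/Z mixture) | OC[C@@H]1C(C)=CC[C@H](C(C)=C)[C@]1(C=CC#N)C | intermediate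
18 | 3-[(1R,2R,6R)-2-(hydroxymethyl)-1,3-dimethyl-6-(prop-1-en-2-yl)cyclohex-3-en-1-yl]propanenitrile | OC[C@@H]1C(C)=CC[C@H](C(C)=C)[C@]1(CCC#N)C | intermediate
19 | 3-[(1R,2R,6R)-2-(hydroxymethyl)-1,3-dimethyl-6-(prop-1-en-2-yl)cyclohex-3-en-1-yl]propan-1-imine | OC[C@@H]1C(C)=CC[C@H](C(C)=C)[C@]1(CCC=N)C | intermediate
20 | 3-[(1R,2R,6R)-2-(hydroxymethyl)-1,3-dimethyl-6-(prop-1-en-2-yl)cyclohex-3-en-1-yl]propanal | OC[C@@H]1C(C)=CC[C@H](C(C)=C)[C@]1(CCC=O)C | intermediate
21 | (3R,5S,9R,10R)-drim-7-ene-3,11-diol | O[C@@H]1CC[C@@]2(C)[C@H](CO)C(C)=CC[C@@H]2C1(C)C | intermediate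
22 | umbelliferone (7-hydroxy-2H-chromen-2-one) | Oc1ccc2ccc(=O)oc2c1 | starting material
23 | 7-{[(3R,5S,9R,10R)-3-hydroxydrim-7-en-11-yl]oxy}-2H-chromen-2-one | O[C@@H]1CC[C@@]2(C)[C@H](COc3ccc4ccc(=O)oc4c3)C(C)=CC[C@@H]2C1(C)C | intermediate
24 | (3R,5S,9R,10R)-11-[(2-oxo-2H-chromen-7-yl)oxy]drim-7-en-3-yl acetate | CC(=O)O[C@@H]1CC[C@@]2(C)[C@H](COc3ccc4ccc(=O)oc4c3)C(C)=CC[C@@H]2C1(C)C | target

**Step count**

Total steps: 16. Longest linear sequence: 16 (1 to 24; compounds 3, 7, 9 and 22 are added along the way).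

**Steps most likely to fail**

Step 6. The cycloaddition may stall because the ester tether has to reach its disfavoured s-cis arrangement and the dienophile is trisubstituted. The cationic catalyst may also be held by the ester or ionise the dienyl C–O bond, and face selection may be incomplete. The fallback sets out from 8 and comes back at 13, and uses the thermal intramolecular Diels–Alder of dienyl mesaconates together with a covalent resolving group. Acid 8 would be coupled through 10 with (4S)-4-benzyl-oxazolidin-2-one (t-BuCOCl, Et3N, LiCl) to give the auxiliary-bearing triene (2E)-3-methylpenta-2,4-dien-1-yl (2E)-4-[(4S)-4-benzyl-2-oxo-1,3-oxazolidin-3-yl]-2-methyl-4-oxobut-2-enoate F1. Heating F1 (toluene, 110 °C, BHT) should give the trans-fused lactones as two diastereomers, the wanted (3aR,7S,7aS) lactone imide F2 and the (3aS,7R,7aR) lactone imide F3. These would be separated by chromatography or crystallisation. Thiolysis of F2 with LiSEt as in step 7 releases the auxiliary and gives 13.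

Step 14. Addition of the C4 radical to the aldehyde is reversible and the two faces of the carbonyl may be poorly distinguished, so C3 may form as a mixture. Hydrogen-atom transfer to the ring B alkene or early reduction of the radical may also cost material. The fallback sets out from 20 and comes back at 23, and sets C3 by hydride delivery to a ketone, which is established for 4,4-dimethyl-3-ketones of this ring system. The cyclisation would be run without regard to C3 to give (5S,9R,10R)-drim-7-ene-3,11-diol as a C3 epimer mixture F4. Mitsunobu etherification with 22 then gives the C3-epimeric 7-{[(5S,9R,10R)-3-hydroxydrim-7-en-11-yl]oxy}-2H-chromen-2-one F5. Dess–Martin oxidation converges both epimers on 7-{[(5S,9R,10R)-3-oxodrim-7-en-11-yl]oxy}-2H-chromen-2-one F6. NaBH4 (MeOH/CH2Cl2, −20 °C, short contact to spare the coumarin) should attack axially, on the face away from the axial C4 and C10 methyls, and give the equatorial alcohol 23.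

Step 11. Olefination may be slow because the aldehyde sits on a quaternary carbon and is largely closed as the lactol, and the freed C11 hydroxyl may add back to the unsaturated nitrile. The fallback sets out from 15 and comes back at 17, and works on a free aldehyde with the hydroxyl masked. LiAlH4 (THF, 0 °C) would reduce 15 to [(1R,2R,6R)-1,3-dimethyl-6-(prop-1-en-2-yl)cyclohex-3-ene-1,2-diyl]dimethanol F7. TBSCl/imidazole (CH2Cl2, −20 °C) should silylate the less hindered C11 hydroxyl and give [(1R,2R,6R)-2-{[(tert-butyldimethylsilyl)oxy]methyl}-1,3-dimethyl-6-(prop-1-en-2-yl)cyclohex-3-en-1-yl]methanol F8. Dess–Martin oxidation gives (1R,2R,6R)-2-{[(tert-butyldimethylsilyl)oxy]methyl}-1,3-dimethyl-6-(prop-1-en-2-yl)cyclohex-3-ene-1-carbaldehyde F9. Horner–Wadsworth–Emmons reaction with diethyl cyanomethylphosphonate and NaH (THF, 0 °C to rt) gives 3-[(1R,2R,6R)-2-{[(tert-butyldimethylsilyl)oxy]methyl}-1,3-dimethyl-6-(prop-1-en-2-yl)cyclohex-3-en-1-yl]prop-2-enenitrile F10. HF·pyridine (THF, 0 °C) removes the silyl group under non-basic conditions and gives 17.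

**Further compounds**

F1 | step 6 | (2E)-3-methylpenta-2,4-dien-1-yl (2E)-4-[(4S)-4-benzyl-2-oxo-1,3-oxazolidin-3-yl]-2-methyl-4-oxobut-2-enoate | C=C/C(C)=C/COC(=O)/C(C)=C/C(=O)N1[C@@H](Cc2ccccc2)COC1=O
F2 | step 6 | (3aR,7S,7aS)-7-{[(4S)-4-benzyl-2-oxo-1,3-oxazolidin-3-yl]carbonyl}-4,7a-dimethyl-3a,6,7,7a-tetrahydro-2-benzofuran-1(3H)-one | O=C1OC[C@@H]2C(C)=CC[C@H](C(=O)N3[C@@H](Cc4ccccc4)COC3=O)[C@@]12C
F3 | step 6 | (3aS,7R,7aR)-7-{[(4S)-4-benzyl-2-oxo-1,3-oxazolidin-3-yl]carbonyl}-4,7a-dimethyl-3a,6,7,7a-tetrahydro-2-benzofuran-1(3H)-one | O=C1OC[C@H]2C(C)=CC[C@@H](C(=O)N3[C@@H](Cc4ccccc4)COC3=O)[C@]12C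
F4 | step 14 | (5S,9R,10R)-drim-7-ene-3,11-diol, C3 epimer mixture | OC1CC[C@@]2(C)[C@H](CO)C(C)=CC[C@@H]2C1(C)C
F5 | step 14 | 7-{[(5S,9R,10R)-3-hydroxydrim-7-en-11-yl]oxy}-2H-chromen-2-one, C3 epimer mixture | OC1CC[C@@]2(C)[C@H](COc3ccc4ccc(=O)oc4c3)C(C)=CC[C@@H]2C1(C)C
F6 | step 14 | 7-{[(5S,9R,10R)-3-oxodrim-7-en-11-yl]oxy}-2H-chromen-2-one | O=C1CC[C@@]2(C)[C@H](COc3ccc4ccc(=O)oc4c3)C(C)=CC[C@@H]2C1(C)C
F7 | step 11 | [(1R,2R,6R)-1,3-dimethyl-6-(prop-1-en-2-yl)cyclohex-3-ene-1,2-diyl]dimethanol | OC[C@@H]1C(C)=CC[C@H](C(C)=C)[C@]1(CO)C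
F8 | step 11 | [(1R,2R,6R)-2-{[(tert-butyldimethylsilyl)oxy]methyl}-1,3-dimethyl-6-(prop-1-en-2-yl)cyclohex-3-en-1-yl]methanol | CC(C)(C)[Si](C)(C)OC[C@@H]1C(C)=CC[C@H](C(C)=C)[C@]1(CO)C
F9 | step 11 | (1R,2R,6R)-2-{[(tert-butyldimethylsilyl)oxy]methyl}-1,3-dimethyl-6-(prop-1-en-2-yl)cyclohex-3-ene-1-carbaldehyde | CC(C)(C)[Si](C)(C)OC[C@@H]1C(C)=CC[C@H](C(C)=C)[C@]1(C=O)C
F10 | step 11 | 3-[(1R,2R,6R)-2-{[(tert-butyldimethylsilyl)oxy]methyl}-1,3-dimethyl-6-(prop-1-en-2-yl)cyclohex-3-en-1-yl]prop-2-enenitrile | CC(C)(C)[Si](C)(C)OC[C@@H]1C(C)=CC[C@H](C(C)=C)[C@]1(C=CC#N)C
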